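The numbers in the tables were generated by integration on assumed constants, and the scatter is random.

- Which flask ends richer in product is read here from how much product appears for each trapped intermediate formed. The two flasks are set against each other here by that split.

in all of them: substrate 1.6 M; coupling partner 1.12 M
- Tuesday's: capture agent 0.48 M; free catalyst 270 mM; temperature 45 °C; run made earlier
- Sunday's: capture agent 0.48 M; free catalyst 990 mM; temperature 56 °C; run made earlier
- spring: capture agent 0.480 M; free catalyst 800 mM; at 40 °C throughout; time 6.0 h
- dusk: capture agent 0.480 M; free catalyst 180 mM; at 60 °C until 3.0 h, from then on at 40 °C; time 6.0 h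

- Tuesday's (time / h: product / %, trapped intermediate / %): 0.833: 1.9, 1.3; 2.00: 2.1, 3.3; 4.00: 4.1, 9.7; 6.00: 4.3, 13.0; 8.00: 6.5, 14.7
- Sunday's (time / h: product / %, trapped intermediate / %): 0.833: 7.8, 10.4; 1.50: 15.1, 17.6; 2.50: 24.0, 23.7; 3.00: 29.5, 25.4; 4.00: 33.5, 25.8

(each reading ± 1 percentage point)

- the flask that ends with the higher share of product in all that became product or trapped intermediate, or "neither" when 2 percentage points or less lies between them (spring / dusk / neither)
- share of product in all that became product or trapped intermediate, spring
- share of product in all that became product or trapped intermediate, dusk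

- what was read earlier has a scatter of 1 percentage point, one standard deviation
- a reading or a percentage of product counts all its forms, free or not

- Let x be that split, in percent of substrate, with share x/(x + 1). The zero of the scale is x = 1, the even split, and x is a selectivity factor.
- At nearly equal trapped intermediate, Tuesday's reads 0.423 at 4.00 h and Sunday's reads 0.750 at 0.833 h. This reckoning gives the whole change to temperature, taking ln x as straight in temperature.
- That yields the hot split number, product per trapped intermediate at 60 °C, 0.924, and 0.326 at 40 °C. Spring therefore gets a share of 24.6%.
- The level: Tuesday's trapped intermediate reaches 14.7%, below its catalyst charge of 16.9% of substrate. Sunday's reaches 25.8%, below its capture charge of 30.0%. The smaller charge looks like the limiting reagent, so dusk should level near 11.2%.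
- The slope: per catalyst, the two early readings differ by a factor 1.40. Scaled to dusk and drawn straight, the line reaches 7.70% at the knee, 3.0 h.
- After cooling, the slower line could add 4.16%, more than the 3.55% missing. Weighting xh and the cold split by these two stretches gives dusk 42.4%.
- The forecast says dusk, with spring 30% and dusk 41%, from “one activated intermediate that splits between the partner”; its spring stands above this reckoning's.

    substrate + free catalyst → catalyst intermediate A (k = 0.0362 M⁻¹ min⁻¹, Ea = 65.0 kJ mol⁻¹)
    coupling partner + catalyst intermediate A ⇌ catalyst intermediate B (K = 0.659 M⁻¹, k = 0.0508 M⁻¹ min⁻¹, Ea = 62.0 kJ mol⁻¹, ΔH = −47.0 kJ mol⁻¹)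
    catalyst intermediate B ⇌ catalyst intermediate C (K = 3.10, k = 0.529 min⁻¹, Ea = 94.0 kJ mol⁻¹, ΔH = −21.0 kJ mol⁻¹)
    catalyst intermediate C → free catalyst + product (k = 0.0556 min⁻¹, Ea = 102 kJ mol⁻¹)
    crystals ⇌ product, rate k5*(cs5 - [product]) while solid is left; crystals form when [product] > cs5 (solubility = 0.0610 M, k = 0.0358 min⁻¹)
    capture agent + catalyst intermediate C → trapped intermediate (k = 0.174 M⁻¹ min⁻¹, Ea = 55.0 kJ mol⁻¹)
    (constants at 60 °C)

- The flasks give dusk: dusk 43.0%, spring 29.7%. At 6.0 h, 90.5% of dusk's catalyst stands as trapped intermediate. At 3.0 h, dusk's product per trapped intermediate is 0.796, against the hot split number 0.924.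
- In the neighbour of dusk with 0.29 M of capture agent, this reckoning assumes that both lines of trapped intermediate fall in proportion to capture agent and that x goes inversely with it, so xh becomes 1.53. The two lines then reach 7.17%, below the catalyst level of 11.2%, while product comes to 8.47%, which gives a share of 54.2%. The simulated neighbour gives 57.0%, with 8.65% of substrate charged standing as trapped intermediate at 6.0 h.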